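**Plan**

1. Cuts: the CH2–CH2 bridge between decalin C2 and dioxane C6' (made as a C=C), the exocyclic C1=CH2 bond, the C2–C3 bond of ring B, and the two ring A bonds of a Diels–Alder adduct; in the dioxane the O–C3', O–C6' and C3'–Cα bonds.
2. Enabling feature (decalin locants C1 (C=CH2), C2 (quaternary), C3 (CHMe), C4, C4a, C5=C6(Me), C7, C8, C8a): C2 lies α to a C1 carbonyl and its CH2 arm can be an ester, while the neighbouring C3 carries a methyl that can be CH2SO2Ph. C2–C3 is therefore the bond between a β-keto ester enolate on ring A and an (E)-vinyl sulfone on the C4a side chain.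
3. Forward order: ring A by Diels–Alder (step 2), ring B by the Michael closure (step 8), the 1,2-dioxane separately from geranyl acetate (steps 14–23), union by Julia–Kocienski olefination (step 24), saturation of the bridge (step 25). The exocyclic methylene is released last from a β-hydroxysilane (step 26), so that it never meets the reductant.
4. Stereochemistry: C4a/C8a from the organocatalytic endo Diels–Alder; C2/C3 from the lithium-chelated chair of the Michael step; Cα/C3' from (E)-crotylboration followed by SN2 inversion at C3'; C6' from Sharpless epoxidation followed by perhydrolysis with inversion.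

Key step: step 8

Assumption: the acidic α-carbon of 7–10 and 12 and the carbinol carbon C1 of 14–18, 32 and 33 are carried as epimer mixtures because both are erased later (enolate in step 8, elimination in step 26); ylide 11 is taken as purchasable (otherwise one step from Ph3P=CH2 and PhSO2F).

**Route**

Step 1
Reactants: 1 diethyl (2-methylallyl)phosphonate; 2 3-[(tert-butyldimethylsilyl)oxy]propanal
Product: 3 tert-butyl(dimethyl){[(3E)-5-methylhexa-3,5-dien-1-yl]oxy}silane
Conditions: n-BuLi, THF/HMPA, −78 °C → rt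
Reagents that add atoms: none
Why: Horner–Wadsworth–Emmons olefination of the lithiated allylic phosphonate at its α-carbon; elimination from the more stable adduct should give the (E)-diene.

Step 2
Reactants: 3 silyloxy diene; 4 acrolein
Product: 5 (1S,2R)-2-{2-[(tert-butyldimethylsilyl)oxy]ethyl}-4-methylcyclohex-3-ene-1-carbaldehyde
Conditions: (5R)-5-benzyl-2,2,3-trimethylimidazolidin-4-one·HCl (20 mol %), MeCN/H2O (95:5), 0 °C
Reagents that add atoms: none
Why: Iminium-activated Diels–Alder reaction in which the substituted diene terminus bonds to the α-carbon of acrolein; the benzyl group of the (5R)-catalyst blocks one face of the (E)-iminium so that C1 should form as S, and the endo transition state places the side chain cis to the formyl group (C2 = R).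

Step 3
Reactants: 5 cyclohexenecarbaldehyde; 6 methyl propanoate
Product: 7 methyl 3-[(1S,2R)-2-{2-[(tert-butyldimethylsilyl)oxy]ethyl}-4-methylcyclohex-3-en-1-yl]-3-hydroxy-2-methylpropanoate (mixture at the two new centres)
Conditions: LiN(iPr)2, THF, −78 °C; AcOH
Reagents that add atoms: none
Why: Aldol addition of the lithium ester enolate at −78 °C, faster than enolisation of the α-branched aldehyde; the two new centres are erased by step 4 and by the enolate of step 8.

Step 4
Reactants: 7 β-hydroxy ester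
Product: 8 methyl 3-[(1S,2R)-2-{2-[(tert-butyldimethylsilyl)oxy]ethyl}-4-methylcyclohex-3-en-1-yl]-2-methyl-3-oxopropanoate
Conditions: Dess–Martin periodinane, NaHCO3, CH2Cl2, 0 °C → rt
Reagents that add atoms: none
Why: Dess–Martin oxidation of the secondary alcohol to the β-keto ester under buffered, non-basic conditions that leave the ring carbon C1 and the silyl ether untouched.

Step 5
Reactants: 8 silyl ether keto ester
Product: 9 methyl 3-[(1S,2R)-2-(2-hydroxyethyl)-4-methylcyclohex-3-en-1-yl]-2-methyl-3-oxopropanoate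
Conditions: HF·pyridine, THF, 0 °C
Reagents that add atoms: none
Why: Fluoride-driven desilylation under mildly acidic conditions, which should not epimerise the cis-disubstituted ring or cleave the keto ester.

Step 6
Reactants: 9 hydroxy keto ester
Product: 10 methyl 2-methyl-3-[(1S,2R)-4-methyl-2-(2-oxoethyl)cyclohex-3-en-1-yl]-3-oxopropanoate
Conditions: Dess–Martin periodinane, NaHCO3, CH2Cl2, 0 °C
Reagents that add atoms: none
Why: Dess–Martin oxidation of the primary alcohol (free in equilibrium with its hemiketal) to the aldehyde without base, so that the keto ester does not condense with it.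

Step 7
Reactants: 10 keto ester aldehyde; 11 (phenylsulfonylmethylene)triphenylphosphorane
Product: 12 methyl 2-methyl-3-[(1S,2R)-4-methyl-2-[(2E)-3-(phenylsulfonyl)prop-2-en-1-yl]cyclohex-3-en-1-yl]-3-oxopropanoate
Conditions: CH2Cl2, 40 °C (no added base)
Reagents that add atoms: none
Why: Wittig olefination with a sulfonyl-stabilised ylide; without added base the acidic keto ester stays protonated and uncyclised, and the stabilised ylide should give the (E)-vinyl sulfone.

Step 8
Reactants: 12 keto ester vinyl sulfone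
Product: 13 methyl (2R,3S,4aR,8aS)-2,6-dimethyl-1-oxo-3-[(phenylsulfonyl)methyl]-1,2,3,4,4a,7,8,8a-octahydronaphthalene-2-carboxylate
Conditions: LiOtBu (0.2 equiv), THF, −40 → 0 °C; AcOH
Reagents that add atoms: none
Why: Sub-stoichiometric LiOtBu deprotonates only the β-keto ester, the lithium-chelated enolate adds through C2 to the β-carbon (C3) of the vinyl sulfone, and the resulting α-sulfonyl carbanion is protonated by unreacted keto ester, which regenerates the enolate. The reaction type is the known intramolecular Michael addition of β-keto ester enolates to vinyl sulfones. Ring B closes 6-exo-trig (the enolate C=C lies inside the forming ring) through a chair. C2 is controlled by the chelate and by ring A: the ester, held syn to the enolate oxygen, ends equatorial and the methyl axial, and the enolate face is fixed because the alternative chair would place C8 of the cis-attached ring A and the C2 methyl 1,3-diaxial. C3 is controlled by the (E)-acceptor lying pseudo-equatorial in that chair, which leaves CH2SO2Ph equatorial. The step needs C- over O-alkylation and no epimerisation at C8a; the soft sulfone acceptor with irreversible C–C bond formation should secure the first, catalytic base at low temperature with an acidic quench the second.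

Step 9
Reactants: 13 decalone keto ester
Product: 14 methyl (2R,3S,4aR,8aS)-1-hydroxy-2,6-dimethyl-3-[(phenylsulfonyl)methyl]-1-[(trimethylsilyl)methyl]-1,2,3,4,4a,7,8,8a-octahydronaphthalene-2-carboxylate
Conditions: Me3SiCH2Li, CeCl3, THF, −78 °C; AcOH
Reagents that add atoms: (trimethylsilyl)methyllithium, [Li]C[Si](C)(C)C
Why: 1,2-Addition of the organocerium reagent (first half of a Peterson olefination): the small, weakly basic nucleophile should add to the hindered C1 ketone faster than it attacks the neopentyl ester or deprotonates C8a or the sulfone, and the carbinol configuration is irrelevant because C1 becomes sp2 in step 26.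

Step 10
Reactants: 14 β-hydroxysilane ester
Product: 15 (2S,3S,4aR,8aS)-2-(hydroxymethyl)-2,6-dimethyl-3-[(phenylsulfonyl)methyl]-1-[(trimethylsilyl)methyl]-1,2,3,4,4a,7,8,8a-octahydronaphthalen-1-ol
Conditions: iBu2AlH, CH2Cl2, −78 → 0 °C; aq. NaK tartrate
Reagents that add atoms: none
Why: Aluminium hydride reduction of the ester to the primary alcohol; the sulfone, the alkene and the C–Si bond are inert to iBu2AlH.

Step 11
Reactants: 15 diol sulfone
Product: 16 (2S,3S,4aR,8aS)-2-(hydroxymethyl)-2,3,6-trimethyl-1-[(trimethylsilyl)methyl]-1,2,3,4,4a,7,8,8a-octahydronaphthalen-1-ol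
Conditions: Mg, MeOH, 50 °C
Reagents that add atoms: none
Why: Reductive desulfonylation by electron transfer from magnesium in methanol (C–S cleavage, then protonation) turns CH2SO2Ph into the C3 methyl without touching a stereocentre.

Step 12
Reactants: 16 diol
Product: 17 (2R,3S,4aR,8aS)-2,3,6-trimethyl-2-{[(1-phenyl-1H-tetrazol-5-yl)sulfanyl]methyl}-1-[(trimethylsilyl)methyl]-1,2,3,4,4a,7,8,8a-octahydronaphthalen-1-ol
Conditions: 1-phenyl-1H-tetrazole-5-thiol, PPh3, DIAD, THF, 0 → 45 °C
Reagents that add atoms: 1-phenyl-1H-tetrazole-5-thiol, Sc1nnnn1-c1ccccc1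
Why: Mitsunobu thioetherification: the acidic thiol displaces the activated primary (neopentyl) oxygen, while the hindered tertiary carbinol cannot be activated.

Step 13
Reactants: 17 tetrazolyl sulfide
Product: 18 (2R,3S,4aR,8aS)-2,3,6-trimethyl-2-{[(1-phenyl-1H-tetrazol-5-yl)sulfonyl]methyl}-1-[(trimethylsilyl)methyl]-1,2,3,4,4a,7,8,8a-octahydronaphthalen-1-ol
Conditions: (NH4)6Mo7O24·4H2O (10 mol %), 30 % H2O2, EtOH, 0 °C → rt
Reagents that add atoms: hydrogen peroxide, OO
Why: Molybdate-catalysed oxidation of the sulfide to the sulfone, which should be faster than epoxidation of the unactivated trisubstituted alkene.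

Step 14
Reactants: 19 geranyl acetate
Product: 20 (2E)-3-methyl-6-oxohex-2-en-1-yl acetate
Conditions: O3 (1.0 equiv), pyridine, CH2Cl2, −78 °C
Reagents that add atoms: ozone, [O-][O+]=O
Why: Ozonolysis with one equivalent of ozone selects the electron-richer 6,7-alkene over the alkene deactivated by the allylic acetate, and pyridine decomposes the carbonyl oxide in the flask so that the aldehyde forms directly.

Step 15
Reactants: 20 acetoxy aldehyde
Product: 22 (2E,6S,7R)-6-hydroxy-3,7-dimethylnona-2,8-dien-1-yl acetate, via diisopinocampheylborinate 21 (not isolated)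
Conditions: (E)-but-2-ene, KOtBu, n-BuLi, THF, −78 → −45 °C; (+)-Ipc2BOMe; BF3·OEt2; 20, −78 °C; then NaBO3·4H2O, THF/H2O, rt
Reagents that add atoms: (E)-but-2-ene, C/C=C/C
Why: Crotylboration through a closed chair transition state: the (E)-crotyl group gives the anti relationship, and the isopinocampheyl ligands of the (−)-α-pinene series direct addition to the Re face of the aldehyde, which should give 6S,7R.

Step 16
Reactants: 22 anti homoallylic alcohol
Product: 23 (2E,6S,7R)-3,7-dimethyl-6-[(methylsulfonyl)oxy]nona-2,8-dien-1-yl acetate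
Conditions: MsCl, Et3N, CH2Cl2, 0 °C
Reagents that add atoms: methanesulfonyl chloride, CS(=O)(=O)Cl
Why: O-Sulfonylation of the secondary alcohol with retention prepares C6 for the later displacement.

Step 17
Reactants: 23 acetate mesylate
Product: 24 (2E,6S,7R)-1-hydroxy-3,7-dimethylnona-2,8-dien-6-yl methanesulfonate
Conditions: K2CO3 (cat.), MeOH, 0 °C
Reagents that add atoms: none
Why: Base-catalysed methanolysis (transesterification) of the primary allylic acetate; the secondary mesylate should survive these mild conditions.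

Step 18
Reactants: 24 allylic alcohol
Product: 25 (3S,4R)-1-[(2R,3R)-3-(hydroxymethyl)-2-methyloxiran-2-yl]-4-methylhex-5-en-3-yl methanesulfonate
Conditions: Ti(OiPr)4 (cat.), D-(−)-diethyl tartrate, tBuOOH, 4 Å MS, CH2Cl2, −20 °C
Reagents that add atoms: tert-butyl hydroperoxide, CC(C)(C)OO
Why: Sharpless asymmetric epoxidation of the (E)-allylic alcohol: reagent control by D-(−)-diethyl tartrate should give the (2R,3R)-epoxide, and the terminal alkene, which has no allylic hydroxyl, is not epoxidised.

Step 19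
Reactants: 25 epoxy alcohol
Product: 26 (3R,4S,7S,8R)-7-hydroperoxy-8,9-dihydroxy-3,7-dimethylnon-1-en-4-yl methanesulfonate
Conditions: H2O2 (anhydrous, in Et2O), H3PMo12O40 (cat.), Et2O, rt
Reagents that add atoms: hydrogen peroxide, OO
Why: Acid-catalysed perhydrolysis of the epoxide at its tertiary carbon with inversion sets the quaternary peroxy carbon (later C6') as S and leaves a 1,2-diol as the handle for step 23.

Step 20
Reactants: 26 hydroperoxy mesylate
Product: 27 (1R)-1-[(3S,6R)-6-[(2R)-but-3-en-2-yl]-3-methyl-1,2-dioxan-3-yl]ethane-1,2-diol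
Conditions: KOtBu (1.05 equiv), 18-crown-6, THF, −20 → 0 °C
Reagents that add atoms: none
Why: Intramolecular alkylation of the hydroperoxide anion (6-exo-tet SN2): the hydroperoxide is far more acidic than the alcohols, and displacement of the mesylate with inversion sets C3' as R.

Step 21
Reactants: 27 vinyl dioxane diol
Product: 29 (2S)-2-[(3R,6S)-6-[(1R)-1,2-dihydroxyethyl]-6-methyl-1,2-dioxan-3-yl]propanoic acid, via dioxanylpropanal 28 (not isolated)
Conditions: O3, MeCN/H2O (9:1), 0 °C; then NaClO2, NaH2PO4, 2-methyl-2-butene, tBuOH, 0 °C → rt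
Reagents that add atoms: ozone, [O-][O+]=O; sodium chlorite, [Na+].[O-]Cl=O
Why: Ozonolysis in aqueous acetonitrile gives the aldehyde directly (water traps the carbonyl oxide), and Pinnick oxidation in the same flask converts it to the acid before the α-centre can epimerise; the dialkyl peroxide and the diol are inert to both oxidants.

Step 22
Reactants: 29 dioxane acid
Product: 30 methyl (2S)-2-[(3R,6S)-6-[(1R)-1,2-dihydroxyethyl]-6-methyl-1,2-dioxan-3-yl]propanoate
Conditions: Me3SiCHN2, MeOH/PhMe, 0 °C
Reagents that add atoms: (trimethylsilyl)diazomethane, C[Si](C)(C)C=[N+]=[N-]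
Why: Esterification of the acid with (trimethylsilyl)diazomethane in methanol, neutral conditions that spare the base-sensitive β-peroxy ester.

Step 23
Reactants: 30 dioxane diol ester
Product: 31 methyl (2S)-2-[(3R,6S)-6-formyl-6-methyl-1,2-dioxan-3-yl]propanoate
Conditions: NaIO4, THF/pH 7 buffer, 0 °C → rt
Reagents that add atoms: none
Why: Glycol cleavage with periodate (Malaprade reaction) turns the diol into the non-enolisable α-peroxy aldehyde.

Step 24
Reactants: 18 decalin tetrazolyl sulfone; 31 dioxane aldehyde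
Product: 32 methyl (2S)-2-[(3R,6S)-6-{(E)-2-[(2S,3S,4aR,8aS)-1-hydroxy-2,3,6-trimethyl-1-[(trimethylsilyl)methyl]-1,2,3,4,4a,7,8,8a-octahydronaphthalen-2-yl]ethenyl}-6-methyl-1,2-dioxan-3-yl]propanoate
Conditions: LiN(SiMe3)2 (2.1 equiv), THF, −78 °C; then 31, −78 °C → rt; AcOH
Reagents that add atoms: none
Why: Julia–Kocienski olefination: the lithiated tetrazolyl sulfone adds to the non-enolisable aldehyde, and Smiles rearrangement with loss of SO2 and tetrazolate gives the alkene, which between two quaternary carbons can only be E; the second equivalent of base holds the tertiary carbinol as a lithium alkoxide, which does not undergo Peterson elimination.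

Step 25
Reactants: 32 bridged alkene
Product: 33 methyl (2S)-2-[(3R,6R)-6-{2-[(2R,3S,4aR,8aS)-1-hydroxy-2,3,6-trimethyl-1-[(trimethylsilyl)methyl]-1,2,3,4,4a,7,8,8a-octahydronaphthalen-2-yl]ethyl}-6-methyl-1,2-dioxan-3-yl]propanoate
Conditions: 2-nitrobenzenesulfonylhydrazide (excess, in portions), Et3N, CH2Cl2, rt
Reagents that add atoms: none
Why: Diimide reduction (concerted syn transfer of H2) should saturate the disubstituted alkene while leaving the O–O bond, the ester and the much less reactive trisubstituted ring A alkene; the exocyclic methylene is still masked and cannot compete.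

Step 26
Reactants: 33 saturated β-hydroxysilane
Product: 34 methyl (2S)-2-[(3R,6R)-6-methyl-6-{2-[(2R,3S,4aR,8aS)-2,3,6-trimethyl-1-methylidene-1,2,3,4,4a,7,8,8a-octahydronaphthalen-2-yl]ethyl}-1,2-dioxan-3-yl]propanoate (CNP0144520.2)
Conditions: 48 % aq. HF, MeCN, 0 °C
Reagents that add atoms: none
Why: Acid-promoted Peterson elimination of the β-hydroxysilane (through the β-silyl-stabilised cation) forms only the exocyclic C1=CH2 bond, under conditions that the dioxane and the methyl ester tolerate.

**Compound list**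

1 | diethyl (2-methylallyl)phosphonate | C=C(C)CP(=O)(OCC)OCC | starting material
2 | 3-[(tert-butyldimethylsilyl)oxy]propanal | O=CCCO[Si](C)(C)C(C)(C)C | starting material
3 | tert-butyl(dimethyl){[(3E)-5-methylhexa-3,5-dien-1-yl]oxy}silane | C=C(C)/C=C/CCO[Si](C)(C)C(C)(C)C | intermediate
4 | acrolein | C=CC=O | starting material
5 | (1S,2R)-2-{2-[(tert-butyldimethylsilyl)oxy]ethyl}-4-methylcyclohex-3-ene-1-carbaldehyde | O=C[C@H]1CCC(C)=C[C@H]1CCO[Si](C)(C)C(C)(C)C | intermediate
6 | methyl propanoate | CCC(=O)OC | starting material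
7 | methyl 3-[(1S,2R)-2-{2-[(tert-butyldimethylsilyl)oxy]ethyl}-4-methylcyclohex-3-en-1-yl]-3-hydroxy-2-methylpropanoate (mixture at C2 and C3 of the propanoate) | COC(=O)C(C)C(O)[C@H]1CCC(C)=C[C@H]1CCO[Si](C)(C)C(C)(C)C | intermediate
8 | methyl 3-[(1S,2R)-2-{2-[(tert-butyldimethylsilyl)oxy]ethyl}-4-methylcyclohex-3-en-1-yl]-2-methyl-3-oxopropanoate (C2 epimers) | COC(=O)C(C)C(=O)[C@H]1CCC(C)=C[C@H]1CCO[Si](C)(C)C(C)(C)C | intermediate
9 | methyl 3-[(1S,2R)-2-(2-hydroxyethyl)-4-methylcyclohex-3-en-1-yl]-2-methyl-3-oxopropanoate (C2 epimers) | COC(=O)C(C)C(=O)[C@H]1CCC(C)=C[C@H]1CCO | intermediate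
10 | methyl 2-methyl-3-[(1S,2R)-4-methyl-2-(2-oxoethyl)cyclohex-3-en-1-yl]-3-oxopropanoate (C2 epimers) | COC(=O)C(C)C(=O)[C@H]1CCC(C)=C[C@H]1CC=O | intermediate
11 | (phenylsulfonylmethylene)triphenylphosphorane | O=S(=O)(C=P(c1ccccc1)(c1ccccc1)c1ccccc1)c1ccccc1 | starting material
12 | methyl 2-methyl-3-[(1S,2R)-4-methyl-2-[(2E)-3-(phenylsulfonyl)prop-2-en-1-yl]cyclohex-3-en-1-yl]-3-oxopropanoate (C2 epimers) | COC(=O)C(C)C(=O)[C@H]1CCC(C)=C[C@H]1C/C=C/S(=O)(=O)c1ccccc1 | intermediate
13 | methyl (2R,3S,4aR,8aS)-2,6-dimethyl-1-oxo-3-[(phenylsulfonyl)methyl]-1,2,3,4,4a,7,8,8a-octahydronaphthalene-2-carboxylate | O=C1[C@H]2CCC(C)=C[C@H]2C[C@H](CS(=O)(=O)c2ccccc2)[C@@]1(C)C(=O)OC | intermediate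
14 | methyl (2R,3S,4aR,8aS)-1-hydroxy-2,6-dimethyl-3-[(phenylsulfonyl)methyl]-1-[(trimethylsilyl)methyl]-1,2,3,4,4a,7,8,8a-octahydronaphthalene-2-carboxylate (C1 epimers) | OC1(C[Si](C)(C)C)[C@H]2CCC(C)=C[C@H]2C[C@H](CS(=O)(=O)c2ccccc2)[C@@]1(C)C(=O)OC | intermediate
15 | (2S,3S,4aR,8aS)-2-(hydroxymethyl)-2,6-dimethyl-3-[(phenylsulfonyl)methyl]-1-[(trimethylsilyl)methyl]-1,2,3,4,4a,7,8,8a-octahydronaphthalen-1-ol (C1 epimers) | OC1(C[Si](C)(C)C)[C@H]2CCC(C)=C[C@H]2C[C@H](CS(=O)(=O)c2ccccc2)[C@@]1(C)CO | intermediate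
16 | (2S,3S,4aR,8aS)-2-(hydroxymethyl)-2,3,6-trimethyl-1-[(trimethylsilyl)methyl]-1,2,3,4,4a,7,8,8a-octahydronaphthalen-1-ol (C1 epimers) | OC1(C[Si](C)(C)C)[C@H]2CCC(C)=C[C@H]2C[C@H](C)[C@@]1(C)CO | intermediate
17 | (2R,3S,4aR,8aS)-2,3,6-trimethyl-2-{[(1-phenyl-1H-tetrazol-5-yl)sulfanyl]methyl}-1-[(trimethylsilyl)methyl]-1,2,3,4,4a,7,8,8a-octahydronaphthalen-1-ol (C1 epimers) | OC1(C[Si](C)(C)C)[C@H]2CCC(C)=C[C@H]2C[C@H](C)[C@@]1(C)CSc1nnnn1-c1ccccc1 | intermediate
18 | (2R,3S,4aR,8aS)-2,3,6-trimethyl-2-{[(1-phenyl-1H-tetrazol-5-yl)sulfonyl]methyl}-1-[(trimethylsilyl)methyl]-1,2,3,4,4a,7,8,8a-octahydronaphthalen-1-ol (C1 epimers) | OC1(C[Si](C)(C)C)[C@H]2CCC(C)=C[C@H]2C[C@H](C)[C@@]1(C)CS(=O)(=O)c1nnnn1-c1ccccc1 | intermediate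
19 | geranyl acetate, (2E)-3,7-dimethylocta-2,6-dien-1-yl acetate | CC(=O)OC/C=C(\C)CCC=C(C)C | starting material
20 | (2E)-3-methyl-6-oxohex-2-en-1-yl acetate | CC(=O)OC/C=C(\C)CCC=O | intermediate
21 | (2E,6S,7R)-6-{[bis(isopinocampheyl)boranyl]oxy}-3,7-dimethylnona-2,8-dien-1-yl acetate | CC(=O)OC/C=C(\C)CC[C@H](OB([C@H]1C[C@H]2C[C@@H]([C@@H]1C)C2(C)C)[C@H]1C[C@H]2C[C@@H]([C@@H]1C)C2(C)C)[C@H](C)C=C | intermediate (not isolated)
22 | (2E,6S,7R)-6-hydroxy-3,7-dimethylnona-2,8-dien-1-yl acetate | CC(=O)OC/C=C(\C)CC[C@H](O)[C@H](C)C=C | intermediate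
23 | (2E,6S,7R)-3,7-dimethyl-6-[(methylsulfonyl)oxy]nona-2,8-dien-1-yl acetate | CC(=O)OC/C=C(\C)CC[C@H](OS(C)(=O)=O)[C@H](C)C=C | intermediate
24 | (2E,6S,7R)-1-hydroxy-3,7-dimethylnona-2,8-dien-6-yl methanesulfonate | OC/C=C(\C)CC[C@H](OS(C)(=O)=O)[C@H](C)C=C | intermediate
25 | (3S,4R)-1-[(2R,3R)-3-(hydroxymethyl)-2-methyloxiran-2-yl]-4-methylhex-5-en-3-yl methanesulfonate | OC[C@H]1O[C@]1(C)CC[C@H](OS(C)(=O)=O)[C@H](C)C=C | intermediate
26 | (3R,4S,7S,8R)-7-hydroperoxy-8,9-dihydroxy-3,7-dimethylnon-1-en-4-yl methanesulfonate | OC[C@@H](O)[C@@](C)(OO)CC[C@H](OS(C)(=O)=O)[C@H](C)C=C | intermediate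
27 | (1R)-1-[(3S,6R)-6-[(2R)-but-3-en-2-yl]-3-methyl-1,2-dioxan-3-yl]ethane-1,2-diol | OC[C@@H](O)[C@]1(C)CC[C@H]([C@H](C)C=C)OO1 | intermediate
28 | (2S)-2-[(3R,6S)-6-[(1R)-1,2-dihydroxyethyl]-6-methyl-1,2-dioxan-3-yl]propanal | OC[C@@H](O)[C@]1(C)CC[C@H]([C@H](C)C=O)OO1 | intermediate (not isolated)
29 | (2S)-2-[(3R,6S)-6-[(1R)-1,2-dihydroxyethyl]-6-methyl-1,2-dioxan-3-yl]propanoic acid | OC[C@@H](O)[C@]1(C)CC[C@H]([C@H](C)C(=O)O)OO1 | intermediate
30 | methyl (2S)-2-[(3R,6S)-6-[(1R)-1,2-dihydroxyethyl]-6-methyl-1,2-dioxan-3-yl]propanoate | OC[C@@H](O)[C@]1(C)CC[C@H]([C@H](C)C(=O)OC)OO1 | intermediate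
31 | methyl (2S)-2-[(3R,6S)-6-formyl-6-methyl-1,2-dioxan-3-yl]propanoate | O=C[C@]1(C)CC[C@H]([C@H](C)C(=O)OC)OO1 | intermediate
32 | methyl (2S)-2-[(3R,6S)-6-{(E)-2-[(2S,3S,4aR,8aS)-1-hydroxy-2,3,6-trimethyl-1-[(trimethylsilyl)methyl]-1,2,3,4,4a,7,8,8a-octahydronaphthalen-2-yl]ethenyl}-6-methyl-1,2-dioxan-3-yl]propanoate (C1 epimers) | OC1(C[Si](C)(C)C)[C@H]2CCC(C)=C[C@H]2C[C@H](C)[C@@]1(C)/C=C/[C@]1(C)CC[C@H]([C@H](C)C(=O)OC)OO1 | intermediate
33 | methyl (2S)-2-[(3R,6R)-6-{2-[(2R,3S,4aR,8aS)-1-hydroxy-2,3,6-trimethyl-1-[(trimethylsilyl)methyl]-1,2,3,4,4a,7,8,8a-octahydronaphthalen-2-yl]ethyl}-6-methyl-1,2-dioxan-3-yl]propanoate (C1 epimers) | OC1(C[Si](C)(C)C)[C@H]2CCC(C)=C[C@H]2C[C@H](C)[C@@]1(C)CC[C@]1(C)CC[C@H]([C@H](C)C(=O)OC)OO1 | intermediate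
34 | methyl (2S)-2-[(3R,6R)-6-methyl-6-{2-[(2R,3S,4aR,8aS)-2,3,6-trimethyl-1-methylidene-1,2,3,4,4a,7,8,8a-octahydronaphthalen-2-yl]ethyl}-1,2-dioxan-3-yl]propanoate | C=C1[C@H]2CCC(C)=C[C@H]2C[C@H](C)[C@@]1(C)CC[C@]1(C)CC[C@H]([C@H](C)C(=O)OC)OO1 | target

**Step count and risks**

Total step count: 26. Longest linear sequence: 16 steps (steps 1–13, then 24–26); the dioxane branch (steps 14–23) has 10 steps.

Steps most likely to fail:

1. Step 25. Hydrogen transfer from diazene to the E-alkene wedged between two fully substituted carbons may be so slow that reduction of the trisubstituted ring A alkene keeps pace, or conversion stalls. Fallback: setting out from 32, the bridge would be saturated by heterogeneous catalytic hydrogenation instead of concerted group transfer (H2, 1 atm, PtO2, EtOAc, 0 °C, stopped after one equivalent of uptake). This mode relies on preferential adsorption of the less substituted alkene, and a hindered dialkyl peroxide should survive it at low temperature. No new compound arises (F0), and the route is rejoined at 33.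

2. Step 20. Base-induced elimination of the secondary mesylate towards the allylic hydrogen, or fragmentation of the β-hydroxy hydroperoxide, may outrun the 6-exo-tet displacement. Fallback: the O–C3' bond would be made by conjugate addition instead of substitution. Setting out from 19, allylic oxidation with SeO2/tBuOOH would give (2E,6E)-3,7-dimethyl-8-oxoocta-2,6-dien-1-yl acetate F1, and NaClO2 oxidation would give (2E,6E)-8-acetoxy-2,6-dimethylocta-2,6-dienoic acid F2. Me3SiCHN2 would give methyl (2E,6E)-8-acetoxy-2,6-dimethylocta-2,6-dienoate F3, and K2CO3/MeOH would give methyl (2E,6E)-8-hydroxy-2,6-dimethylocta-2,6-dienoate F4. Epoxidation with Ti(OiPr)4, D-(−)-diethyl tartrate and tBuOOH would give methyl (2E)-5-[(2R,3R)-3-(hydroxymethyl)-2-methyloxiran-2-yl]-2-methylpent-2-enoate F5, and H2O2 with H3PMo12O40 would give methyl (2E,6S,7R)-6-hydroperoxy-7,8-dihydroxy-2,6-dimethyloct-2-enoate F6. Et2NH in CF3CH2OH would then close the dioxane by intramolecular oxa-Michael addition, and the route is rejoined at 30. C6' would still be fixed by the epoxidation, but C3' and Cα would form without control, so 30 would have to be separated from its diastereomers before step 23.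

3. Step 7. The sulfonyl-stabilised ylide is a weak nucleophile, so olefination may be slower than condensation of the keto ester with its own aldehyde (intramolecular aldol). Fallback: setting out from 10, olefination with diethyl [(phenylsulfonyl)methyl]phosphonate, LiCl and iPr2NEt in MeCN would be run so that vinyl sulfone 12 is not isolated. The lithium chelate present under these conditions would close ring B in the same flask. No new compound arises (F0), and the route is rejoined at 13.

Further compounds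
F0 | step 25 | none | none
F1 | step 20 | (2E,6E)-3,7-dimethyl-8-oxoocta-2,6-dien-1-yl acetate | CC(=O)OC/C=C(\C)CC/C=C(\C)C=O
F2 | step 20 | (2E,6E)-8-acetoxy-2,6-dimethylocta-2,6-dienoic acid | CC(=O)OC/C=C(\C)CC/C=C(\C)C(=O)O
F3 | step 20 | methyl (2E,6E)-8-acetoxy-2,6-dimethylocta-2,6-dienoate | CC(=O)OC/C=C(\C)CC/C=C(\C)C(=O)OC
F4 | step 20 | methyl (2E,6E)-8-hydroxy-2,6-dimethylocta-2,6-dienoate | OC/C=C(\C)CC/C=C(\C)C(=O)OC
F5 | step 20 | methyl (2E)-5-[(2R,3R)-3-(hydroxymethyl)-2-methyloxiran-2-yl]-2-methylpent-2-enoate | OC[C@H]1O[C@]1(C)CC/C=C(\C)C(=O)OC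
F6 | step 20 | methyl (2E,6S,7R)-6-hydroperoxy-7,8-dihydroxy-2,6-dimethyloct-2-enoate | OC[C@@H](O)[C@@](C)(OO)CC/C=C(\C)C(=O)OC
F0 | step 7 | none | none
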